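**Plan**
- Retrosynthesis: remove the 4'-O-benzyl and 8-O-methyl groups, then cut ring A at C8–C8a (back to a 4-hydroxycyclobutenone) and at C4a–C5 (back to dimethyl squarate and a pyranone metallated next to its carbonyl). Ring C is cut at C3–C4 and O1–C8a into an aryl methoxymethyl ketone and a β-ethoxyacryloyl unit, and the ketone at C2–C1' into an aryl bromide and a methoxyacetyl amide.
- Enabling feature: ring A carries oxygen on all four carbons C5–C8, with para hydroxyl-level oxygens at C5/C8 and vicinal methoxyls at C6/C7. This is the C4O4 pattern of dimethyl squarate, so C5–C8 can be fused as one unit across the C4a=C8a bond of a preformed 2-aryl-3-methoxy-4-pyranone.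
- Forward: ring B is bought as the bromide; ring C is built on the aryl ketone by enolate acylation and cyclisation; the pyranone carbon next to C=O is iodinated through directed zincation and joined to squarate; ring A is closed last by thermal ring expansion, followed by 8-O-methylation and debenzylation.
- Stereochemistry: the target has no stereocentre. The only one on the route (the carbinol carbon of the squarate adduct) is formed racemic and becomes the sp2 carbon C5.

Key step: step 6

Remark: the target SMILES has no stereodescriptor and the molecule has no configurationally stable stereo-element, so it is a single achiral compound and no enantioselective step is needed.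

**Step 1**
Reactants: 1 4-bromo-3-methoxyphenol
Product: 2 4-(benzyloxy)-1-bromo-2-methoxybenzene
Conditions: BnBr (1.1 equiv), K2CO3, DMF, 25 °C
Reagents that add atoms: benzyl bromide, BrCc1ccccc1
Why: Williamson ether synthesis; the phenoxide is alkylated quickly by the benzylic bromide and the aryl bromide is inert under these conditions.

**Step 2**
Reactants: 2 4-(benzyloxy)-1-bromo-2-methoxybenzene; 3 N,2-dimethoxy-N-methylacetamide
Product: 5 1-[4-(benzyloxy)-2-methoxyphenyl]-2-methoxyethan-1-one, via aryllithium 4 (not isolated)
Conditions: n-BuLi (1.05 equiv), THF, −78 °C; then 3, −78 → 0 °C; 1 M HCl, 0 °C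
Reagents that add atoms: none
Why: Bromine–lithium exchange is faster than any deprotonation at −78 °C, and the aryllithium adds once to the Weinreb amide because the chelated tetrahedral intermediate releases the ketone only on acidic work-up (Weinreb ketone synthesis).

**Step 3**
Reactants: 5 1-[4-(benzyloxy)-2-methoxyphenyl]-2-methoxyethan-1-one; 6 (E)-3-ethoxyacryloyl chloride
Product: 8 2-[4-(benzyloxy)-2-methoxyphenyl]-3-methoxy-4H-pyran-4-one, via ethoxyenedione 7 (not isolated)
Conditions: LiHMDS (2.2 equiv), THF, −78 °C; 6, −78 → 0 °C; 1 M HCl; then TFA (cat.), PhMe, 25 °C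
Reagents that add atoms: none
Why: C-acylation of the lithium enolate by the β-alkoxyacryloyl chloride (the second equivalent of base takes up the acidic diketone proton), then acid-catalysed 6-endo addition–elimination of the enol oxygen onto the β-ethoxy enone, is the established γ-pyrone annulation of ketones; the ketone oxygen becomes O1 and its α-carbon becomes C3.

**Step 4**
Reactants: 8 2-[4-(benzyloxy)-2-methoxyphenyl]-3-methoxy-4H-pyran-4-one
Product: 10 2-[4-(benzyloxy)-2-methoxyphenyl]-5-iodo-3-methoxy-4H-pyran-4-one, via pyranonylzinc chloride 9 (not isolated)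
Conditions: TMPZnCl·LiCl (1.3 equiv), THF, 25 °C; then I2, THF, 0 °C
Reagents that add atoms: iodine, II
Why: Carbonyl-directed C–H zincation with a TMP-zinc amide, as known for the carbon next to C=O in chromones, should place zinc on C5 and not on the oxygen-bound C6; iodolysis of the C–Zn bond then installs iodine there, and the electron-rich resorcinol ring stays untouched because no arene-iodinating electrophile is generated.

**Step 5**
Reactants: 10 2-[4-(benzyloxy)-2-methoxyphenyl]-5-iodo-3-methoxy-4H-pyran-4-one; 11 dimethyl squarate
Product: 13 4-{6-[4-(benzyloxy)-2-methoxyphenyl]-5-methoxy-4-oxo-4H-pyran-3-yl}-4-hydroxy-2,3-dimethoxycyclobut-2-en-1-one (racemic), via pyranonylmagnesium chloride 12 (not isolated)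
Conditions: i-PrMgCl·LiCl (1.1 equiv), THF, −78 → −40 °C; then cannulated into 11 (1.5 equiv), THF, −78 °C; pH 7 buffer at −78 °C; rapid filtration through Et3N-deactivated silica
Reagents that add atoms: none
Why: Iodine–magnesium exchange on an α-iodo vinylogous ester is fast at low temperature, and the alkenyl Grignard adds 1,2 to one of the two equivalent ketone carbonyls of the squarate, the standard entry to 4-hydroxycyclobutenones; the new carbinol centre is formed racemic, which is immaterial because step 6 destroys it.

**Step 6**
Reactants: 13 4-{6-[4-(benzyloxy)-2-methoxyphenyl]-5-methoxy-4-oxo-4H-pyran-3-yl}-4-hydroxy-2,3-dimethoxycyclobut-2-en-1-one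
Product: 16 4'-benzyloxy-5,8-dihydroxy-3,6,7,2'-tetramethoxyflavone, via dienylketene 14 (not isolated), via 8aH-dienone 15 (not isolated)
Conditions: degassed PhMe (0.02 M), 110 °C, Ar; concentrated under Ar
Reagents that add atoms: none
Why: Heating opens the cyclobutenone by a conrotatory 4π electrocyclic ring opening in which the hydroxyl rotates outward (donor torquoselectivity), so the pyranonyl group lies inward on the (Z)-dienylketene 14, next to the ketene carbon. A 6π disrotatory electrocyclisation then joins the ketene carbon to the C–H carbon of the pyranone (the future C8a) to give dienone 15, and a proton shift from C8a to the C8 oxygen aromatises ring A as the 5,8-hydroquinone. The closest known reaction is the Moore ring expansion of 4-aryl- and 4-alkenyl-4-hydroxycyclobutenones to hydroquinones, here with a γ-pyranone C=C as the 2π partner. Ring A closes in the 6π electrocyclic mode, with C8–C8a as the only new skeletal bond; the squarate methoxyls become 6- and 7-OMe and the two squarate carbonyl carbons become C5 and C8. No stereocentre is created, and the racemic carbinol carbon of 13 ends as sp2 C5. The step needs closure on the C–H carbon rather than on the carbonyl carbon of the pyranone, which is secured because only the former shares a C=C with the attachment carbon and carries a hydrogen for aromatisation, and it needs exclusion of oxygen so that the hydroquinone is not oxidised to the quinone.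

**Step 7**
Reactants: 16 4'-benzyloxy-5,8-dihydroxy-3,6,7,2'-tetramethoxyflavone
Product: 17 4'-benzyloxy-5-hydroxy-3,6,7,8,2'-pentamethoxyflavone
Conditions: MeI (1.2 equiv), K2CO3 (1.5 equiv), degassed acetone, 40 °C, Ar
Reagents that add atoms: iodomethane, CI
Why: Chemoselective Williamson methylation; the 5-hydroxyl is held in a hydrogen bond to C4=O and is much less nucleophilic than the free 8-hydroxyl, the classical basis for leaving the 5-OH of flavones unmethylated with about one equivalent of alkylating agent.

**Step 8**
Reactants: 17 4'-benzyloxy-5-hydroxy-3,6,7,8,2'-pentamethoxyflavone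
Product: 18 5,4'-dihydroxy-3,6,7,8,2'-pentamethoxyflavone
Conditions: H2 (1 atm), 10% Pd/C, EtOAc–MeOH, 25 °C
Reagents that add atoms: none
Why: Catalytic hydrogenolysis of the benzyl aryl ether; the tetrasubstituted conjugated C2=C3 bond, the C4 carbonyl and the methyl ethers are inert under these mild conditions.

**Compound list**
1 | 4-bromo-3-methoxyphenol | COc1cc(O)ccc1Br | starting material
2 | 4-(benzyloxy)-1-bromo-2-methoxybenzene | COc1cc(OCc2ccccc2)ccc1Br | intermediate
3 | N,2-dimethoxy-N-methylacetamide | COCC(=O)N(C)OC | starting material
4 | [4-(benzyloxy)-2-methoxyphenyl]lithium | [Li]c1ccc(OCc2ccccc2)cc1OC | intermediate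
5 | 1-[4-(benzyloxy)-2-methoxyphenyl]-2-methoxyethan-1-one | COCC(=O)c1ccc(OCc2ccccc2)cc1OC | intermediate
6 | (E)-3-ethoxyacryloyl chloride | CCO/C=C/C(Cl)=O | starting material
7 | (4E)-1-[4-(benzyloxy)-2-methoxyphenyl]-5-ethoxy-2-methoxypent-4-ene-1,3-dione (racemic at C2, enolisable) | CCO/C=C/C(=O)C(OC)C(=O)c1ccc(OCc2ccccc2)cc1OC | intermediate
8 | 2-[4-(benzyloxy)-2-methoxyphenyl]-3-methoxy-4H-pyran-4-one | COc1cc(OCc2ccccc2)ccc1-c1occc(=O)c1OC | intermediate
9 | {6-[4-(benzyloxy)-2-methoxyphenyl]-5-methoxy-4-oxo-4H-pyran-3-yl}zinc chloride | COc1cc(OCc2ccccc2)ccc1-c1occ([Zn]Cl)c(=O)c1OC | intermediate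
10 | 2-[4-(benzyloxy)-2-methoxyphenyl]-5-iodo-3-methoxy-4H-pyran-4-one | COc1cc(OCc2ccccc2)ccc1-c1occ(I)c(=O)c1OC | intermediate
11 | dimethyl squarate (3,4-dimethoxycyclobut-3-ene-1,2-dione) | COC1=C(OC)C(=O)C1=O | starting material
12 | {6-[4-(benzyloxy)-2-methoxyphenyl]-5-methoxy-4-oxo-4H-pyran-3-yl}magnesium chloride | COc1cc(OCc2ccccc2)ccc1-c1occ([Mg]Cl)c(=O)c1OC | intermediate
13 | 4-{6-[4-(benzyloxy)-2-methoxyphenyl]-5-methoxy-4-oxo-4H-pyran-3-yl}-4-hydroxy-2,3-dimethoxycyclobut-2-en-1-one (racemic) | COC1=C(OC)C(O)(C1=O)c1coc(-c2ccc(OCc3ccccc3)cc2OC)c(OC)c1=O | intermediate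
14 | (3Z)-4-{6-[4-(benzyloxy)-2-methoxyphenyl]-5-methoxy-4-oxo-4H-pyran-3-yl}-4-hydroxy-2,3-dimethoxybuta-1,3-dien-1-one | O=C=C(OC)/C(OC)=C(O)\c1coc(-c2ccc(OCc3ccccc3)cc2OC)c(OC)c1=O | intermediate
15 | 2-[4-(benzyloxy)-2-methoxyphenyl]-5-hydroxy-3,6,7-trimethoxy-8aH-chromene-4,8-dione (racemic) | O=C1C(OC)=C(OC)C(O)=C2C(=O)C(OC)=C(-c3ccc(OCc4ccccc4)cc3OC)OC12 | intermediate
16 | 4'-benzyloxy-5,8-dihydroxy-3,6,7,2'-tetramethoxyflavone | COc1cc(OCc2ccccc2)ccc1-c1oc2c(O)c(OC)c(OC)c(O)c2c(=O)c1OC | intermediate
17 | 4'-benzyloxy-5-hydroxy-3,6,7,8,2'-pentamethoxyflavone | COc1cc(OCc2ccccc2)ccc1-c1oc2c(OC)c(OC)c(OC)c(O)c2c(=O)c1OC | intermediate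
18 | 5,4'-dihydroxy-3,6,7,8,2'-pentamethoxyflavone | COc1cc(O)ccc1-c1oc2c(OC)c(OC)c(OC)c(O)c2c(=O)c1OC | target

**Step count and risks**
Total: 8 steps. Longest linear sequence: 8 steps, from 1.

Step 6 is the most exposed. The electron-rich 5,8-hydroquinone may be oxidised by traces of oxygen during heating and isolation, and closure of the ketene onto a pyranone C=C is untried and may need longer heating, which makes that loss worse. The result would be hydroquinone/quinone mixtures that cannot be methylated cleanly. The fallback isolates at the quinone oxidation level. Setting out from 13, the thermolysis is run in p-xylene at 138 °C and the crude product is stirred with Ag2O in CH2Cl2 to give 2-[4-(benzyloxy)-2-methoxyphenyl]-3,6,7-trimethoxy-4H-chromene-4,5,8-trione F1, which is purified as the stable quinone. F1 is then reduced with aqueous Na2S2O4 in degassed EtOAc, which returns the route to 16; the organic solution is carried straight into step 7.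

Step 5 is next. The magnesiated pyranone may fragment by β-elimination of the ring oxygen (opening to an alkynyl ketone), or i-PrMgCl may add to the pyranone before the exchange is complete. The fallback replaces the Grignard by a zinc nucleophile and skips the iodide. Setting out from 8, zincation as in step 4 gives 9, which is not iodinated but treated with MgCl2 (1 equiv) and 11 at 0–25 °C. The Lewis-acid-accelerated carbonyl addition of the organozinc should give 13 directly, where the route is rejoined. No compound outside the list is made on this path (F0).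

Step 4 is third. The amide base may remove the more acidic C6–H next to the ring oxygen instead of the C5–H next to the carbonyl, or give mixtures, so that iodine ends on the wrong carbon. The fallback fixes the iodine position by construction. Setting out from 5, the enolate (LiHMDS, THF, −78 °C) is C-acetylated with acetyl chloride to 1-[4-(benzyloxy)-2-methoxyphenyl]-2-methoxybutane-1,3-dione F2. Because the central carbon is blocked by methoxyl, DMF dimethyl acetal (PhMe, 80 °C) should condense at the terminal methyl to give (4E)-1-[4-(benzyloxy)-2-methoxyphenyl]-5-(dimethylamino)-2-methoxypent-4-ene-1,3-dione F3. Iodine in CHCl3 at 25 °C should iodinate the enaminone α-carbon, and the enol oxygen then closes onto the iminium carbon with loss of dimethylamine, the cyclisation used to make 3-iodochromones from enaminones. This gives 10, where the route is rejoined.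

**Further compounds**
F1 | step 6 | 2-[4-(benzyloxy)-2-methoxyphenyl]-3,6,7-trimethoxy-4H-chromene-4,5,8-trione | COc1cc(OCc2ccccc2)ccc1C1=C(OC)C(=O)C2=C(O1)C(=O)C(OC)=C(OC)C2=O
F0 | step 5 | none | none
F2 | step 4 | 1-[4-(benzyloxy)-2-methoxyphenyl]-2-methoxybutane-1,3-dione | CC(=O)C(OC)C(=O)c1ccc(OCc2ccccc2)cc1OC
F3 | step 4 | (4E)-1-[4-(benzyloxy)-2-methoxyphenyl]-5-(dimethylamino)-2-methoxypent-4-ene-1,3-dione | CN(C)/C=C/C(=O)C(OC)C(=O)c1ccc(OCc2ccccc2)cc1OC
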